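**Retrosynthetic overview**
1. Rhodisin is EGCG-(4β→8)-EGCG, so the last step is global hydrogenolysis of its hexadeca-O-benzyl ether.
2. Both gallate esters are disconnected next: double Steglich esterification of the deca-O-benzyl EGC-(4β→8)-EGC diol with 3,4,5-tris(benzyloxy)benzoic acid.
3. The only skeletal disconnection is the C4(upper)–C8(lower) bond, made by Lewis-acid Friedel–Crafts union of a 4β-(2-ethoxyethoxy) penta-O-benzyl-EGC electrophile with penta-O-benzyl-EGC; the electrophile comes from the same monomer by DDQ C4–H oxidation.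
4. No ring is formed: rings A, B and C and the 2R,3R centres of both halves come from commercial (−)-epigallocatechin; only the upper C4 centre is created.

Assumption: the SMILES is read as EGCG-(4β→8)-EGCG (upper unit 2R,3R,4R; lower unit 2R,3R); natural (−)-epigallocatechin (2R,3R) and 3,4,5-tris(benzyloxy)benzoic acid are taken as commercial; the route is a proposal reasoned from known flavan-3-ol chemistry and has not been run.

**Route**

Step 1
Reactants: 1 (−)-epigallocatechin (EGC)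
Product: 2 5,7,3',4',5'-penta-O-benzyl-(−)-epigallocatechin [(2R,3R)-5,7-bis(benzyloxy)-2-(3,4,5-tris(benzyloxy)phenyl)chroman-3-ol]
Conditions: BnBr (5.5 equiv), K2CO3 (6 equiv), degassed DMF, N2, −10 °C → rt, 24 h
Reagents that add atoms: benzyl bromide, BrCc1ccccc1
Why: Williamson ether synthesis, in which K2CO3 deprotonates only the five phenols and the phenoxides are O-benzylated by SN2 on benzyl bromide, while the much less acidic secondary 3-OH stays free and the 2R,3R centres are untouched (no new stereocentre).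

Step 2
Reactants: 2 penta-O-benzyl-(−)-epigallocatechin
Product: 3 (2R,3R,4S)-penta-O-benzyl-4β-(2-ethoxyethoxy)-epigallocatechin
Conditions: DDQ (2 equiv), EtOCH2CH2OH (5 equiv), CH2Cl2, rt, 2 h
Reagents that add atoms: 2-ethoxyethanol, CCOCCO
Why: DDQ benzylic C–H oxidation (hydride abstraction) occurs at C4, the only benzylic position conjugated to the 5,7-dialkoxy ring A, and the resulting flavan-4-yl cation is trapped by 2-ethoxyethanol on the β face, anti to the cis 2-aryl and 3-hydroxy groups, which sets C4 as S (3,4-trans).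

Step 3
Reactants: 3 (2R,3R,4S)-penta-O-benzyl-4β-(2-ethoxyethoxy)-epigallocatechin (electrophile, 1 equiv); 2 penta-O-benzyl-(−)-epigallocatechin (nucleophile, 4 equiv, excess recovered)
Product: 4 deca-O-benzyl-EGC-(4β→8)-EGC (both 3-OH groups free; upper unit 2R,3R,4R, lower unit 2R,3R)
Conditions: Me3SiOTf (0.5 equiv), CH2Cl2, −78 °C, 10 min; aq NaHCO3
Reagents that add atoms: none
Why: Lewis-acid-promoted Friedel–Crafts alkylation, in which Me3SiOTf ionises the benzylic C4 ether of 3 and the more nucleophilic C8 of ring A of 2 attacks the flavan-4-yl cation from the β face, anti to the 3-OH and 2-aryl groups, giving the 4β→8 bond with C4 as R (3,4-trans) while the excess of 2 suppresses self-condensation of 3.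

Step 4
Reactants: 4 deca-O-benzyl-EGC-(4β→8)-EGC; 5 3,4,5-tris(benzyloxy)benzoic acid (incorporated twice)
Product: 6 hexadeca-O-benzyl-rhodisin (perbenzylated EGCG-(4β→8)-EGCG)
Conditions: acid 5 (6 equiv), DCC (6 equiv), DMAP (2 equiv), CH2Cl2, rt → 40 °C, 48 h
Reagents that add atoms: 3,4,5-tris(benzyloxy)benzoic acid (compound 5, incorporated twice), OC(=O)c1cc(OCc2ccccc2)c(OCc2ccccc2)c(OCc2ccccc2)c1
Why: Steglich esterification, in which DCC activates the acid and DMAP transfers the acyl group to both secondary 3-hydroxy groups with retention at C3 and C3'' because no bond to a stereocentre is broken.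

Step 5
Reactants: 6 hexadeca-O-benzyl-rhodisin
Product: 7 Rhodisin
Conditions: H2 (1 atm), Pd(OH)2/C (20 wt%), degassed THF–MeOH–H2O (20:1:1), rt, 16 h; filtration, lyophilisation, ODS chromatography
Reagents that add atoms: none
Why: Catalytic hydrogenolysis of the sixteen aryl benzyl ethers over Pd(OH)2/C releases toluene and leaves the two gallate esters, the ring C ethers, the interflavan C–C bond and all five stereocentres untouched.

**Compound list**

1 | (−)-epigallocatechin (EGC); (2R,3R)-2-(3,4,5-trihydroxyphenyl)chroman-3,5,7-triol | O[C@@H]1Cc2c(O)cc(O)cc2O[C@@H]1c1cc(O)c(O)c(O)c1 | starting material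

2 | 5,7,3',4',5'-penta-O-benzyl-(−)-epigallocatechin; (2R,3R)-5,7-bis(benzyloxy)-2-[3,4,5-tris(benzyloxy)phenyl]chroman-3-ol | O[C@@H]1Cc2c(OCc3ccccc3)cc(OCc3ccccc3)cc2O[C@@H]1c1cc(OCc2ccccc2)c(OCc2ccccc2)c(OCc2ccccc2)c1 | intermediate

3 | (2R,3R,4S)-penta-O-benzyl-4β-(2-ethoxyethoxy)-epigallocatechin; 4-alkoxy group trans to the 3-OH | O[C@@H]1[C@@H](OCCOCC)c2c(OCc3ccccc3)cc(OCc3ccccc3)cc2O[C@@H]1c1cc(OCc2ccccc2)c(OCc2ccccc2)c(OCc2ccccc2)c1 | intermediate

4 | deca-O-benzyl-EGC-(4β→8)-EGC; both 3-OH free, upper unit 2R,3R,4R, lower unit 2R,3R | O[C@@H]1[C@@H](c2c(OCc9ccccc9)cc(OCc9ccccc9)c3c2O[C@H](c2cc(OCc9ccccc9)c(OCc9ccccc9)c(OCc9ccccc9)c2)[C@H](O)C3)c2c(OCc9ccccc9)cc(OCc9ccccc9)cc2O[C@@H]1c1cc(OCc9ccccc9)c(OCc9ccccc9)c(OCc9ccccc9)c1 | intermediate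

5 | 3,4,5-tris(benzyloxy)benzoic acid (tri-O-benzylgallic acid) | OC(=O)c1cc(OCc2ccccc2)c(OCc2ccccc2)c(OCc2ccccc2)c1 | starting material

6 | hexadeca-O-benzyl-rhodisin; perbenzylated EGCG-(4β→8)-EGCG, upper unit 2R,3R,4R, lower unit 2R,3R | O=C(O[C@@H]1[C@@H](c2c(OCc9ccccc9)cc(OCc9ccccc9)c3c2O[C@H](c2cc(OCc9ccccc9)c(OCc9ccccc9)c(OCc9ccccc9)c2)[C@H](OC(=O)c2cc(OCc9ccccc9)c(OCc9ccccc9)c(OCc9ccccc9)c2)C3)c2c(OCc9ccccc9)cc(OCc9ccccc9)cc2O[C@@H]1c1cc(OCc9ccccc9)c(OCc9ccccc9)c(OCc9ccccc9)c1)c1cc(OCc9ccccc9)c(OCc9ccccc9)c(OCc9ccccc9)c1 | intermediate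

7 | Rhodisin; EGCG-(4β→8)-EGCG, upper unit 2R,3R,4R, lower unit 2R,3R | O=C(O[C@@H]1[C@@H](c2c(O)cc(O)c3c2O[C@H](c2cc(O)c(O)c(O)c2)[C@H](OC(=O)c2cc(O)c(O)c(O)c2)C3)c2c(O)cc(O)cc2O[C@@H]1c1cc(O)c(O)c(O)c1)c1cc(O)c(O)c(O)c1 | target

**Totals**
Total step count: 5.
Longest linear sequence: 5 steps (1 → 2 → 3 → 4 → 6 → 7); compound 2 serves both as precursor of the electrophile and as the nucleophile.

**Three steps most likely to fail, with fallbacks**

Step 3 (most risky). Electrophile 3 still carries a free nucleophilic C8, so self-condensation and higher oligomers compete, and separating 4 from the excess of 2 may be laborious. The fallback sets out from 2 and comes back at 7, using a bromine cap. NBS (1.05 equiv, CH2Cl2, −40 → 0 °C) brominates C8 of ring A of 2 to give 8-bromo-penta-O-benzyl-(−)-epigallocatechin F1. DDQ and 2-ethoxyethanol in CH2Cl2 then give 8-bromo-penta-O-benzyl-4β-(2-ethoxyethoxy)-epigallocatechin F2, an electrophile whose own C8 is blocked. Near-equimolar coupling of F2 with 2 (Me3SiOTf, CH2Cl2, −78 °C) gives 8-bromo-deca-O-benzyl-EGC-(4β→8)-EGC F3, bromine on C8 of the upper unit. Esterification with acid 5 (DCC, DMAP, CH2Cl2) gives 8-bromo-hexadeca-O-benzyl-rhodisin F4. Hydrogenolysis (H2, Pd(OH)2/C, Et3N, THF–MeOH–H2O) removes the bromine and all sixteen benzyl groups in one operation to give 7.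

Step 4. The upper 3-OH of 4 is axial and flanked by the C2 aryl group and the bulky C4 flavanyl group, so the second acylation may stall at the mono-gallate. The fallback sets out from 3 (together with 2) and comes back at 6, placing the esters before the coupling. Compound 3 and acid 5 (DCC, DMAP, CH2Cl2) give (2R,3R,4S)-octa-O-benzyl-4β-(2-ethoxyethoxy)-EGCG F5, and 2 with acid 5 under the same conditions gives octa-O-benzyl-EGCG F6. F5 (1 equiv) and F6 (3 equiv) are then joined with Me3SiOTf or Yb(OTf)3 in CH2Cl2 at −40 °C. The 3-O-galloyl group of F5 shields the α face by neighbouring-group participation, so the 4β→8 bond forms, giving 6.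

Step 1. Five phenoxides, three of them on a pyrogallol ring, are exposed to base for hours, which risks air oxidation, C-benzylation at C6/C8 and partial C2 epimerisation. The fallback sets out from 1 and comes back at 2. Ac2O/pyridine gives the air-stable, easily purified (−)-epigallocatechin hexa-O-acetate F7. A one-pot acetate-to-benzyl-ether exchange (NaH, BnBr, DMF, slow addition of 5 equiv H2O, 0 °C) unmasks each phenoxide and benzylates it at once. The far less reactive aliphatic acetate is kept, so the product is penta-O-benzyl-(−)-epigallocatechin 3-O-acetate F8. K2CO3 in MeOH–THF at rt then removes the 3-O-acetate to give 2.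

**Further compounds**

F1 | step 3 | 8-bromo-penta-O-benzyl-(−)-epigallocatechin (2R,3R) | O[C@@H]1Cc2c(OCc3ccccc3)cc(OCc3ccccc3)c(Br)c2O[C@@H]1c1cc(OCc2ccccc2)c(OCc2ccccc2)c(OCc2ccccc2)c1

F2 | step 3 | 8-bromo-penta-O-benzyl-4β-(2-ethoxyethoxy)-epigallocatechin (configuration as in 3) | O[C@@H]1[C@@H](OCCOCC)c2c(OCc3ccccc3)cc(OCc3ccccc3)c(Br)c2O[C@@H]1c1cc(OCc2ccccc2)c(OCc2ccccc2)c(OCc2ccccc2)c1

F3 | step 3 | 8-bromo-deca-O-benzyl-EGC-(4β→8)-EGC (bromine on C8 of the upper unit, configuration as in 4) | O[C@@H]1[C@@H](c2c(OCc9ccccc9)cc(OCc9ccccc9)c3c2O[C@H](c2cc(OCc9ccccc9)c(OCc9ccccc9)c(OCc9ccccc9)c2)[C@H](O)C3)c2c(OCc9ccccc9)cc(OCc9ccccc9)c(Br)c2O[C@@H]1c1cc(OCc9ccccc9)c(OCc9ccccc9)c(OCc9ccccc9)c1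

F4 | step 3 | 8-bromo-hexadeca-O-benzyl-rhodisin (bromine on C8 of the upper unit, configuration as in 6) | O=C(O[C@@H]1[C@@H](c2c(OCc9ccccc9)cc(OCc9ccccc9)c3c2O[C@H](c2cc(OCc9ccccc9)c(OCc9ccccc9)c(OCc9ccccc9)c2)[C@H](OC(=O)c2cc(OCc9ccccc9)c(OCc9ccccc9)c(OCc9ccccc9)c2)C3)c2c(OCc9ccccc9)cc(OCc9ccccc9)c(Br)c2O[C@@H]1c1cc(OCc9ccccc9)c(OCc9ccccc9)c(OCc9ccccc9)c1)c1cc(OCc9ccccc9)c(OCc9ccccc9)c(OCc9ccccc9)c1

F5 | step 4 | (2R,3R,4S)-octa-O-benzyl-4β-(2-ethoxyethoxy)-EGCG | O=C(O[C@@H]1[C@@H](OCCOCC)c2c(OCc3ccccc3)cc(OCc3ccccc3)cc2O[C@@H]1c1cc(OCc2ccccc2)c(OCc2ccccc2)c(OCc2ccccc2)c1)c1cc(OCc2ccccc2)c(OCc2ccccc2)c(OCc2ccccc2)c1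

F6 | step 4 | octa-O-benzyl-EGCG (2R,3R) | O=C(O[C@@H]1Cc2c(OCc3ccccc3)cc(OCc3ccccc3)cc2O[C@@H]1c1cc(OCc2ccccc2)c(OCc2ccccc2)c(OCc2ccccc2)c1)c1cc(OCc2ccccc2)c(OCc2ccccc2)c(OCc2ccccc2)c1

F7 | step 1 | (−)-epigallocatechin hexa-O-acetate (2R,3R) | CC(=O)O[C@@H]1Cc2c(OC(C)=O)cc(OC(C)=O)cc2O[C@@H]1c1cc(OC(C)=O)c(OC(C)=O)c(OC(C)=O)c1

F8 | step 1 | penta-O-benzyl-(−)-epigallocatechin 3-O-acetate (2R,3R) | CC(=O)O[C@@H]1Cc2c(OCc3ccccc3)cc(OCc3ccccc3)cc2O[C@@H]1c1cc(OCc2ccccc2)c(OCc2ccccc2)c(OCc2ccccc2)c1
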